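**Retrosynthetic overview**

1. Feature (carotenoid numbering: ring C1–C6 with CMe2 = C1 and carbinol = C3; chain C7–C15, then C15'–C8'): the methyl-bearing E-alkene C9=C10 is bonded directly to the alkyne C7≡C8 on ring carbon C6. The unit ring–C≡C–C(CH3)=CH– is therefore the syn methyl/metal adduct of a ring-bound buta-1,3-diyne.
2. C15=C15' is the last C–C bond (Wittig): C20 hydroxy phosphonium salt + C10 aldehyde acetal OHC–CH=C(CH3)–CH=CH–CH=C(CH3)–CH(OMe)2. Mild acid then frees C8'HO.
3. C9–CH3 and C10–C11 are cut together (key step, one pot): ring butadiyne + AlMe3 + (1E,3E)-dienyl iodide, by Zr-catalysed methylalumination and Pd/Zn coupling, give the whole C20 tetraenyne.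
4. C6–C7: enol triflate of silylated (4R,6R)-actinol + trimethylsilylbutadiynylzinc. C3 comes from ketoisophorone by enzymatic C=C reduction, then substrate-controlled C=O reduction.
5. Rings: none is formed. The single six-membered ring enters with ketoisophorone, and only its C5=C6 alkene is installed, through the enol triflate.

Key step: step 9

Remark on the chemistry: the C10 Wittig partner must carry its free CHO on the CH= terminus (8,8-dimethoxy-3,7-dimethyl pattern). The regioisomer with CHO on the C(CH3)= terminus would move the C13' and C9' methyl groups by one carbon each.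

Remark on the chemistry: triethyl 3-methyl-4-phosphonocrotonate is assumed to be used as the commercial E/Z mixture, because its allylic anion is configurationally mobile.

**Fragment A: ring butadiyne**

Step 1
Reactants: 1 ketoisophorone (2,6,6-trimethylcyclohex-2-ene-1,4-dione)
Product: 2 (6R)-levodione, (6R)-2,2,6-trimethylcyclohexane-1,4-dione
Conditions: ene-reductase OYE2 of baker's yeast, NADP+ (cat.), glucose dehydrogenase, D-glucose, phosphate buffer pH 7, 30 °C
Reagents that add atoms: none
Why: Biocatalytic asymmetric conjugate reduction (flavin-dependent ene-reductase): hydride and proton add trans across the enedione C=C inside an active site that presents one face only, which should set the methyl-bearing carbon C6 as R.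

Step 2
Reactants: 2 (6R)-levodione
Product: 3 (4R,6R)-actinol, (4R,6R)-4-hydroxy-2,2,6-trimethylcyclohexanone (OH and C6-CH3 trans)
Conditions: H2, neutral Raney Ni, MeOH, rt; chromatography or crystallisation
Reagents that add atoms: none
Why: Chemoselective, substrate-controlled heterogeneous hydrogenation of a ketone: only the C4 carbonyl is accessible (C1 is flanked by CMe2 and CHMe), and in the chair with equatorial C6 methyl the axial C2 methyl blocks the axial approach, so hydrogen should arrive equatorially and give mainly the axial 4R alcohol trans to the C6 methyl, the minor cis isomer being removed on purification.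

Step 3
Reactants: 3 (4R,6R)-actinol
Product: 4 (4R,6R)-4-(tert-butyldimethylsilyloxy)-2,2,6-trimethylcyclohexanone
Conditions: TBSCl, imidazole, DMF, rt
Reagents that add atoms: tert-butyldimethylsilyl chloride, CC(C)(C)[Si](C)(C)Cl
Why: Imidazole-promoted silylation of a secondary alcohol gives an ether that survives strong base, organozinc reagents, AlMe3 and carbonate methanolysis, and no stereocentre is touched.

Step 4
Reactants: 4 silylated actinol
Product: 6 (4R)-4-(tert-butyldimethylsilyloxy)-2,6,6-trimethylcyclohex-1-en-1-yl trifluoromethanesulfonate, via lithium enolate 5 (not isolated)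
Conditions: LiN(iPr)2, THF, −78 to 0 °C; PhNTf2, −78 °C to rt
Reagents that add atoms: N-phenylbis(trifluoromethanesulfonimide), O=S(=O)(N(c1ccccc1)S(=O)(=O)C(F)(F)F)C(F)(F)F
Why: Enol triflate formation: the ketone has a single alpha hydrogen (on the CHMe carbon), so deprotonation gives one enolate whose O-sulfonylation fixes the tetrasubstituted alkene (carotenoid C5=C6), erases the no longer needed methyl-bearing stereocentre and leaves the silyloxy carbon (carotenoid C3, R) untouched.

Step 5
Reactants: 6 enol triflate; 7 1,4-bis(trimethylsilyl)buta-1,3-diyne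
Product: 10 tert-butyl(dimethyl){[(1R)-3,5,5-trimethyl-4-(4-trimethylsilylbuta-1,3-diyn-1-yl)cyclohex-3-en-1-yl]oxy}silane, via lithium trimethylsilylbutadiynide 8 (not isolated), via trimethylsilylbutadiynylzinc chloride 9 (not isolated)
Conditions: 7, MeLi·LiBr, THF, 0 °C to rt; ZnCl2, THF, 0 °C; then 6, Pd(PPh3)4 (5 mol %), THF, rt to 50 °C
Reagents that add atoms: none
Why: Selective mono-desilylation of 7 by MeLi, transmetalation to zinc and Negishi alkynyl–alkenyl coupling at the enol triflate form C6–C7; the copper-free zinc protocol avoids oxidative diyne homocoupling, and the LiCl formed in the flask assists oxidative addition of the triflate.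

Step 6
Reactants: 10 silylated ring diyne
Product: 11 tert-butyl{[(1R)-4-(buta-1,3-diyn-1-yl)-3,5,5-trimethylcyclohex-3-en-1-yl]oxy}dimethylsilane
Conditions: K2CO3 (cat.), MeOH–THF, 0 °C; dried and carried on at once as a solution
Reagents that add atoms: none
Why: Base-catalysed protiodesilylation of an alkynylsilane: methoxide attacks the unhindered, acetylide-releasing SiMe3 group far faster than the bulky silyl ether, so only the diyne terminus is unmasked.

**Fragment B: dienyl iodide**

Step 7
Reactants: 12 (E)-3-methylpent-2-en-4-yn-1-ol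
Product: 13 tert-butyl(dimethyl){[(2E)-3-methylpent-2-en-4-yn-1-yl]oxy}silane
Conditions: TBSCl, imidazole, CH2Cl2, 0 °C to rt
Reagents that add atoms: tert-butyldimethylsilyl chloride, CC(C)(C)[Si](C)(C)Cl
Why: Imidazole-promoted silylation of a primary allylic alcohol removes the acidic O–H before hydrozirconation and leaves the E alkene unchanged.

Step 8
Reactants: 13 silylated enynol
Product: 15 tert-butyl{[(2E,4E)-5-iodo-3-methylpenta-2,4-dien-1-yl]oxy}dimethylsilane, via alkenylzirconocene chloride 14 (not isolated)
Conditions: Cp2Zr(H)Cl, THF, rt, dark; I2, THF, 0 °C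
Reagents that add atoms: iodine, II
Why: Hydrozirconation–iodinolysis: Cp2Zr(H)Cl adds syn to the terminal alkyne and places zirconium on the terminal carbon, the trisubstituted alkene is too hindered to react, and I2 cleaves the C–Zr bond with retention to give the 4E iodide.

**Key coupling and C20 phosphonium salt**

Step 9
Reactants: 11 ring butadiyne; 15 dienyl iodide; 16 trimethylaluminium
Product: 19 (3R)-7,8-didehydro-3-hydroxyretinol bis(tert-butyldimethylsilyl) ether (all-E C20 tetraenyne), via alkenyldimethylalane 17 (not isolated), via alkenylzinc chloride 18 (not isolated)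
Conditions: 16 (2 equiv), Cp2ZrCl2 (0.25 equiv), ClCH2CH2Cl, 0 °C to rt; volatiles removed in vacuo; THF, ZnCl2 (1 equiv), 15, Pd(PPh3)4 (5 mol %), 0 °C to rt
Reagents that add atoms: trimethylaluminium 16, C[Al](C)C (supplies the C9 methyl group)
Why: Cp2ZrCl2 and AlMe3 form a chloride-bridged Zr–Al methyl species that adds CH3 and metal in a concerted four-centre syn fashion across the terminal C9≡C10 triple bond of 11, CH3 going to the substituted carbon C9 and aluminium ending on the CH terminus C10 (alane 17). ZnCl2 then relays the alkenyl group to zinc (18), zerovalent palladium inserts into the C–I bond of 15, and transmetalation followed by reductive elimination forms C10–C11 with retention at both partners, so C9=C10, C11=C12 and C13=C14 should all be E. The reaction type is the zirconium-catalysed Negishi methylalumination of terminal alkynes run in one pot with the Pd/Zn alkenyl–alkenyl Negishi coupling, as practised on terminal alkynes conjugated to further unsaturation in polyene and carotenoid work; the alkynyl group on C9 is simply another unsaturated substituent on such a terminal alkyne. No ring closes and no stereocentre is created, C3 being a remote spectator under its silyl ether. Site selectivity (C9≡C10 over C7≡C8) rests on the internal alkyne being disubstituted and shielded by the C1 gem-dimethyl and C5 methyl groups, and regioselectivity rests on the preference of the bulky metal for the unsubstituted terminus. Deprotonation of the acidic diyne C–H is held back by the non-coordinating chlorinated solvent, in which carbometalation outruns metalation, and excess AlMe3 is stripped off before the coupling so that methyl transfer to 15 cannot compete.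

Step 10
Reactants: 19 C20 bis(silyl ether)
Product: 20 (3R)-7,8-didehydro-3-hydroxyretinol, (2E,4E,6E)-9-[(4R)-4-hydroxy-2,6,6-trimethylcyclohex-1-en-1-yl]-3,7-dimethylnona-2,4,6-trien-8-yn-1-ol
Conditions: Bu4NF (3 equiv), THF, 0 °C to rt, dark
Reagents that add atoms: none
Why: Fluoride-induced cleavage of both silyl ethers, driven by Si–F bond formation, proceeds without acid and should leave the polyenyne geometry and C3 alone.

Step 11
Reactants: 20 C20 diol
Product: 21 [(2E,4E,6E)-9-[(4R)-4-hydroxy-2,6,6-trimethylcyclohex-1-en-1-yl]-3,7-dimethylnona-2,4,6-trien-8-yn-1-yl]triphenylphosphonium bromide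
Conditions: PPh3·HBr, MeOH, 0 °C to rt, dark, argon
Reagents that add atoms: triphenylphosphine hydrobromide, [Br-].c1ccc(cc1)[PH+](c1ccccc1)c1ccccc1
Why: Phosphonium salt formation from an allylic alcohol as practised in carotenoid synthesis: HBr ionises only the primary polyenylic C15–OH to a delocalised cation that PPh3 captures at the least hindered terminus C15, whereas the isolated secondary C3–OH cannot ionise under these conditions.

**Fragment C: C10 aldehyde acetal**

Step 12
Reactants: 22 1,1-dimethoxypropan-2-one (pyruvaldehyde dimethyl acetal); 23 triethyl phosphonoacetate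
Product: 25 ethyl (2E)-4,4-dimethoxy-3-methylbut-2-enoate, via sodium phosphonoacetate carbanion 24 (not isolated)
Conditions: NaH, THF, 0 °C to rt
Reagents that add atoms: triethyl phosphonoacetate 23, CCOC(=O)CP(=O)(OCC)OCC
Why: Horner–Wadsworth–Emmons olefination of a methyl ketone, in which the bulkier CH(OMe)2 group should end up trans to the ester (E), any Z isomer being removed by chromatography.

Step 13
Reactants: 25 C5 ester
Product: 26 (2E)-4,4-dimethoxy-3-methylbut-2-en-1-ol
Conditions: iBu2AlH (2.2 equiv), CH2Cl2, −78 °C; aq. potassium sodium tartrate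
Reagents that add atoms: none
Why: 1,2-Reduction of an enoate by iBu2AlH at low temperature, with a non-acidic tartrate work-up that keeps the dimethyl acetal.

Step 14
Reactants: 26 C5 alcohol
Product: 27 (2E)-4,4-dimethoxy-3-methylbut-2-enal
Conditions: MnO2, CH2Cl2, rt
Reagents that add atoms: none
Why: Allylic oxidation by MnO2 under neutral heterogeneous conditions stops at the enal and disturbs neither the acetal nor the E alkene.

Step 15
Reactants: 27 C5 aldehyde; 28 triethyl 3-methyl-4-phosphonocrotonate
Product: 30 ethyl (2E,4E,6E)-8,8-dimethoxy-3,7-dimethylocta-2,4,6-trienoate, via lithium phosphonocrotonate carbanion 29 (not isolated)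
Conditions: 28, n-BuLi, DMPU, THF, −78 °C; then 27, −78 to 0 °C
Reagents that add atoms: triethyl 3-methyl-4-phosphonocrotonate 28, CCOC(=O)/C=C(\C)CP(=O)(OCC)OCC
Why: Vinylogous Horner–Wadsworth–Emmons olefination as used for retinoates: the delocalised anion reacts at its phosphorus-bearing carbon to form the new C4=C5 alkene E, the lithium/DMPU conditions favour the 2E geometry, and minor 2Z material is separated by chromatography.

Step 16
Reactants: 30 C10 ester
Product: 31 (2E,4E,6E)-8,8-dimethoxy-3,7-dimethylocta-2,4,6-trien-1-ol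
Conditions: iBu2AlH (2.2 equiv), CH2Cl2, −78 °C; aq. potassium sodium tartrate
Reagents that add atoms: none
Why: 1,2-Reduction of the trienoate by iBu2AlH at low temperature with a neutral work-up, which the acetal and the triene survive.

Step 17
Reactants: 31 C10 alcohol
Product: 32 (2E,4E,6E)-8,8-dimethoxy-3,7-dimethylocta-2,4,6-trienal
Conditions: MnO2, CH2Cl2, rt, dark
Reagents that add atoms: none
Why: Allylic oxidation by MnO2 gives the trienal with its free CHO on the CH= terminus (future C15') while the future C8' stays masked as the acetal.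

**Endgame**

Step 18
Reactants: 21 C20 phosphonium bromide; 32 C10 aldehyde acetal
Product: 34 (3R)-3-hydroxy-7,8-didehydro-8'-apo-β-caroten-8'-al dimethyl acetal (all-E), via C20 phosphorus ylide 33 (not isolated)
Conditions: NaOMe (1.2 equiv), CH2Cl2–MeOH, 0 °C to rt, dark, argon
Reagents that add atoms: none
Why: Wittig olefination of a semistabilised polyenyl ylide and a polyenal, the standard C20 + C10 carotenoid coupling, forms C15=C15'; NaOMe deprotonates only the phosphonium CH2, the free C3–OH and the acetal are inert, and the E isomer should dominate, any 15Z isomer being removed by chromatography or crystallisation.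

Step 19
Reactants: 34 C30 acetal
Product: 35 target, (2E,4E,6E,8E,10E,12E,14E)-17-[(4R)-4-hydroxy-2,6,6-trimethylcyclohex-1-en-1-yl]-2,6,11,15-tetramethylheptadeca-2,4,6,8,10,12,14-heptaen-16-ynal
Conditions: pyridinium p-toluenesulfonate (cat.), acetone–H2O, rt, dark
Reagents that add atoms: water, O
Why: Acetal hydrolysis: the oxocarbenium ion is stabilised by the whole polyene, so a very weak acid suffices and should neither ionise the C3 alcohol nor isomerise the chain.

**Compound list**

1 | ketoisophorone | CC1=CC(=O)CC(C)(C)C1=O | starting material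
2 | (6R)-levodione | C[C@H]1C(=O)C(C)(C)CC(=O)C1 | intermediate
3 | (4R,6R)-actinol | C[C@H]1C(=O)C(C)(C)C[C@H](O)C1 | intermediate
4 | (4R,6R)-4-(tert-butyldimethylsilyloxy)-2,2,6-trimethylcyclohexanone | C[C@H]1C(=O)C(C)(C)C[C@H](O[Si](C)(C)C(C)(C)C)C1 | intermediate
5 | lithium enolate of 4 | CC1=C([O-])C(C)(C)C[C@H](O[Si](C)(C)C(C)(C)C)C1.[Li+] | intermediate
6 | (4R)-4-(tert-butyldimethylsilyloxy)-2,6,6-trimethylcyclohex-1-en-1-yl triflate | CC1=C(OS(=O)(=O)C(F)(F)F)C(C)(C)C[C@H](O[Si](C)(C)C(C)(C)C)C1 | intermediate
7 | 1,4-bis(trimethylsilyl)buta-1,3-diyne | C[Si](C)(C)C#CC#C[Si](C)(C)C | starting material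
8 | lithium trimethylsilylbutadiynide | [Li]C#CC#C[Si](C)(C)C | intermediate
9 | trimethylsilylbutadiynylzinc chloride | Cl[Zn]C#CC#C[Si](C)(C)C | intermediate
10 | C-silylated ring butadiyne | CC1=C(C#CC#C[Si](C)(C)C)C(C)(C)C[C@H](O[Si](C)(C)C(C)(C)C)C1 | intermediate
11 | tert-butyl{[(1R)-4-(buta-1,3-diyn-1-yl)-3,5,5-trimethylcyclohex-3-en-1-yl]oxy}dimethylsilane | CC1=C(C#CC#C)C(C)(C)C[C@H](O[Si](C)(C)C(C)(C)C)C1 | intermediate
12 | (E)-3-methylpent-2-en-4-yn-1-ol | C#C/C(C)=C/CO | starting material
13 | silyl ether of 12 | C#C/C(C)=C/CO[Si](C)(C)C(C)(C)C | intermediate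
14 | (1E,3E)-dienylzirconocene chloride | C1=CC(C=C1)[Zr](Cl)(/C=C/C(C)=C/CO[Si](C)(C)C(C)(C)C)C1C=CC=C1 | intermediate
15 | tert-butyl{[(2E,4E)-5-iodo-3-methylpenta-2,4-dien-1-yl]oxy}dimethylsilane | I/C=C/C(C)=C/CO[Si](C)(C)C(C)(C)C | intermediate
16 | trimethylaluminium | C[Al](C)C | starting material
17 | (E)-C10 alkenyldimethylalane | CC1=C(C#C/C(C)=C/[Al](C)C)C(C)(C)C[C@H](O[Si](C)(C)C(C)(C)C)C1 | intermediate
18 | (E)-C10 alkenylzinc chloride | CC1=C(C#C/C(C)=C/[Zn]Cl)C(C)(C)C[C@H](O[Si](C)(C)C(C)(C)C)C1 | intermediate
19 | C20 tetraenyne bis(tert-butyldimethylsilyl) ether | CC1=C(C#C/C(C)=C/C=C/C(C)=C/CO[Si](C)(C)C(C)(C)C)C(C)(C)C[C@H](O[Si](C)(C)C(C)(C)C)C1 | intermediate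
20 | (3R)-7,8-didehydro-3-hydroxyretinol | CC1=C(C#C/C(C)=C/C=C/C(C)=C/CO)C(C)(C)C[C@H](O)C1 | intermediate
21 | C20 hydroxy phosphonium bromide | CC1=C(C#C/C(C)=C/C=C/C(C)=C/C[P+](c2ccccc2)(c2ccccc2)c2ccccc2)C(C)(C)C[C@H](O)C1.[Br-] | intermediate
22 | 1,1-dimethoxypropan-2-one | CC(=O)C(OC)OC | starting material
23 | triethyl phosphonoacetate | CCOC(=O)CP(=O)(OCC)OCC | starting material
24 | sodium carbanion of 23 | [Na+].CCOC(=O)[CH-]P(=O)(OCC)OCC | intermediate
25 | ethyl (2E)-4,4-dimethoxy-3-methylbut-2-enoate | CCOC(=O)/C=C(\C)C(OC)OC | intermediate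
26 | (2E)-4,4-dimethoxy-3-methylbut-2-en-1-ol | OC/C=C(\C)C(OC)OC | intermediate
27 | (2E)-4,4-dimethoxy-3-methylbut-2-enal | O=C/C=C(\C)C(OC)OC | intermediate
28 | triethyl 3-methyl-4-phosphonocrotonate (sold as E/Z mixture, E drawn) | CCOC(=O)/C=C(\C)CP(=O)(OCC)OCC | starting material
29 | lithium carbanion of 28 (delocalised) | [Li+].CCOC(=O)C=C(C)[CH-]P(=O)(OCC)OCC | intermediate
30 | ethyl (2E,4E,6E)-8,8-dimethoxy-3,7-dimethylocta-2,4,6-trienoate | CCOC(=O)/C=C(C)/C=C/C=C(\C)C(OC)OC | intermediate
31 | (2E,4E,6E)-8,8-dimethoxy-3,7-dimethylocta-2,4,6-trien-1-ol | OC/C=C(C)/C=C/C=C(\C)C(OC)OC | intermediate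
32 | (2E,4E,6E)-8,8-dimethoxy-3,7-dimethylocta-2,4,6-trienal | O=C/C=C(C)/C=C/C=C(\C)C(OC)OC | intermediate
33 | C20 phosphorus ylide | CC1=C(C#C/C(C)=C/C=C/C(C)=C/C=P(c2ccccc2)(c2ccccc2)c2ccccc2)C(C)(C)C[C@H](O)C1 | intermediate
34 | C30 dimethyl acetal | CC1=C(C#C/C(C)=C/C=C/C(C)=C/C=C/C=C(C)/C=C/C=C(\C)C(OC)OC)C(C)(C)C[C@H](O)C1 | intermediate
35 | (3R)-3-hydroxy-7,8-didehydro-8'-apo-β-caroten-8'-al | CC1=C(C#C/C(C)=C/C=C/C(C)=C/C=C/C=C(C)/C=C/C=C(\C)C=O)C(C)(C)C[C@H](O)C1 | target

**Step count**

- Total step count: 19.
- Longest linear sequence: 11 steps (1–6, 9–11, 18, 19).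

**Steps most likely to fail**

Step 9. The acidic diyne terminus may be metalated to an aluminium acetylide instead of being carbometalated. The diyne may also oligomerise under the Lewis acid, methyl may leak to C10, a second addition may occur at C7≡C8, or methyl rather than alkenyl may be transferred in the coupling.

The fallback buys the C9=C10 alkene instead of making it. It sets out from triflate 6 and returns at diol 20.
- Sonogashira coupling of 6 with enynol 12 (Pd(PPh3)4, CuI, iPr2NH, DMF) should give the C15 enynol F1.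
- MnO2 oxidation should give the C15 enynal F2.
- Horner–Wadsworth–Emmons olefination with carbanion 29, made from 28 as in step 15, should give the ethyl C20 tetraenynoate F3.
- iBu2AlH reduction should give the 3-O-silyl C20 alcohol F4.
- Bu4NF then frees diol 20.

Step 11. Ionisation gives a cation delocalised from C15 to C9 and into the alkyne. Bond rotation in the cation may therefore cost E geometry at C9=C10 or C13=C14. Proton loss to an anhydro-type hydrocarbon or phosphine capture at an internal carbon may also erode the salt.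

The fallback reverses the polarity of the C15=C15' olefination, so the acetylenic half never becomes a cation. It sets out from diol 20 and C10 alcohol 31 and returns at acetal 34.
- MnO2 oxidises only the allylic alcohol of 20 to (3R)-7,8-didehydro-3-hydroxyretinal F5.
- Alcohol 31 is converted under non-acidic conditions (MsCl, Et3N, then LiBr, THF, −40 to 0 °C) into the trienyl bromide F6.
- PPh3 is added directly to give the C10 acetal phosphonium bromide F7.
- Wittig reaction of F7 with F5 (NaOMe, CH2Cl2–MeOH) forms the same C15=C15' bond and gives 34.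

Step 5. Oxidative addition at the tetrasubstituted triflate next to the quaternary carbon may be slow. Diyne homocoupling or S–O cleavage back to the ketone could then take over.

The fallback builds C6–C7 by carbonyl addition. It sets out from ketone 4 and lithium diynide 8 and returns at 10.
- 1,2-Addition of 8 to 4 (CeCl3, THF, −78 to 0 °C) should give the tertiary diynyl carbinol F8.
- Dehydration with POCl3 in pyridine can lose a proton only from the CHMe carbon, because the other neighbour is quaternary. It should therefore give the tetrasubstituted alkene of 10.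

**Further compounds**

F1 | step 9 | (2E)-5-[(4R)-4-(tert-butyldimethylsilyloxy)-2,6,6-trimethylcyclohex-1-en-1-yl]-3-methylpent-2-en-4-yn-1-ol | CC1=C(C#C/C(C)=C/CO)C(C)(C)C[C@H](O[Si](C)(C)C(C)(C)C)C1
F2 | step 9 | (2E)-5-[(4R)-4-(tert-butyldimethylsilyloxy)-2,6,6-trimethylcyclohex-1-en-1-yl]-3-methylpent-2-en-4-ynal | CC1=C(C#C/C(C)=C/C=O)C(C)(C)C[C@H](O[Si](C)(C)C(C)(C)C)C1
F3 | step 9 | ethyl (2E,4E,6E)-9-[(4R)-4-(tert-butyldimethylsilyloxy)-2,6,6-trimethylcyclohex-1-en-1-yl]-3,7-dimethylnona-2,4,6-trien-8-ynoate | CC1=C(C#C/C(C)=C/C=C/C(C)=C/C(=O)OCC)C(C)(C)C[C@H](O[Si](C)(C)C(C)(C)C)C1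
F4 | step 9 | (2E,4E,6E)-9-[(4R)-4-(tert-butyldimethylsilyloxy)-2,6,6-trimethylcyclohex-1-en-1-yl]-3,7-dimethylnona-2,4,6-trien-8-yn-1-ol | CC1=C(C#C/C(C)=C/C=C/C(C)=C/CO)C(C)(C)C[C@H](O[Si](C)(C)C(C)(C)C)C1
F5 | step 11 | (3R)-7,8-didehydro-3-hydroxyretinal | CC1=C(C#C/C(C)=C/C=C/C(C)=C/C=O)C(C)(C)C[C@H](O)C1
F6 | step 11 | (2E,4E,6E)-8-bromo-1,1-dimethoxy-2,6-dimethylocta-2,4,6-triene | BrC/C=C(C)/C=C/C=C(\C)C(OC)OC
F7 | step 11 | [(2E,4E,6E)-8,8-dimethoxy-3,7-dimethylocta-2,4,6-trien-1-yl]triphenylphosphonium bromide | c1ccccc1[P+](c1ccccc1)(c1ccccc1)C/C=C(C)/C=C/C=C(\C)C(OC)OC.[Br-]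
F8 | step 5 | (4R,6R)-4-(tert-butyldimethylsilyloxy)-2,2,6-trimethyl-1-(4-trimethylsilylbuta-1,3-diyn-1-yl)cyclohexan-1-ol (epimers at C1) | C[C@H]1C(O)(C#CC#C[Si](C)(C)C)C(C)(C)C[C@H](O[Si](C)(C)C(C)(C)C)C1
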